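The earlier runs and the new flask stem from a simulated flask for substances that don't exist, and the scatter is random.

Per cent of the two substrates charged together is the unit of the readings, so without exchange a reading times 2 is the fraction of its own substrate gone. If the substrates only react, and each goes first-order in itself and in [partner] and [free catalyst], each decays with a drifting time constant, but both drift with the same product of [partner] and [free catalyst]. Integrated, the logarithm of each fraction left is a rate constant times one shared integral, which cancels in the ratio of the two logarithms, left-handed over right-handed. That ratio is the selectivity factor s, constant without exchange however partner and catalyst fare, and early in epsilon, at 0.500 h, it reads 2.89.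

| run | time / h | left-handed product / % | right-handed product / % |
|---|---|---|---|
| epsilon | 0.250 | 4.3 | 1.7 |
| epsilon | 0.500 | 7.4 | 2.7 |
| epsilon | 1.33 | 10.7 | 3.8 |
| epsilon | 3.00 | 14.3 | 4.9 |
| gamma | 0.833 | 20.7 | 7.9 |
| gamma | 1.50 | 24.5 | 8.8 |
| gamma | 2.50 | 27.3 | 10.9 |
| gamma | 3.00 | 28.0 | 10.5 |

(each reading ± 0.3 percentage points)

For whoever takes over the bench: the flask below holds both substrates, partner, free catalyst, impurity and added ligand, and is to be read at 3.0 h. It stays closed and the bath steady.

| setting | epsilon | gamma | flask |
|---|---|---|---|
| left-handed substrate | 0.47 M | 0.47 M | 0.47 M |
| right-handed substrate | 0.47 M | 0.47 M | 0.47 M |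
| partner | 1.1 equiv | 4.4 equiv | 2.20 equiv |
| free catalyst | 0.087 mol% | 0.087 mol% | 0.087 mol% |
| impurity | 0.25 mM | 0.25 mM | 0.25 mM |
| added ligand | 0.80 mM | 0.80 mM | 0.80 mM |
| remark | run made earlier | run made earlier |  |
| time |  |  | 3.0 h |

- left-handed product and right-handed product together, in percent of the left-handed substrate and right-handed substrate charged together, at 3.0 h
- excess of left-handed product over right-handed product in the product at 3.0 h
- whether the exchange between left-handed substrate and right-handed substrate keeps pace with the reaction: how far the product's excess at 3.0 h gets from its value without exchange to its value with instant exchange (above 80% keeps pace, below 20% hardly takes part, else lags behind)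

- free catalyst is single-handed; left-handed substrate and right-handed substrate are mirror images of each other, charged as a racemate, each of them at the stated concentration
- the numbers in the tables scatter by 0.3 percentage points (one standard deviation)
- an excess is below zero if the other one leads

Gamma at 3.00 h reads s = 3.48, while instant exchange, holding the product ratio at the early s, would read 3.84 at that yield. My reckoning therefore puts gamma 62.1% of the way, measured in s and not in the product's excess, and loosely given the scatter, and from that estimate expects this flask to lag behind. The forecast gives 28%, 47% and keeps pace, differing from me on pace: “The left/right product ratio stays near 2.7 from 6% to 38% total yield”.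

The flask gives 28.0%, 46.8% and lags behind, 70% of the way.

    free catalyst + added ligand ⇌ idle complex (K = 1300 L mol⁻¹, k = 0.330 L mol⁻¹ s⁻¹)
    free catalyst + impurity → spent catalyst (k = 23.0 L mol⁻¹ s⁻¹)
    partner + free catalyst + right-handed substrate → free catalyst + right-handed product (k = 0.450 L² mol⁻² s⁻¹)
    2 partner → homo dimer (k = 2.30 × 10⁻⁴ L mol⁻¹ s⁻¹)
    partner + free catalyst + left-handed substrate → free catalyst + left-handed product (k = 1.30 L² mol⁻² s⁻¹)
    left-handed substrate ⇌ right-handed substrate (k = 4.20 × 10⁻⁴ s⁻¹)

At 3.00 h in this flask the right-handed substrate leads the left-handed among what remains by 0.558%. The same ratio of logarithms, s, comes to 3.28 in this flask, higher than the early epsilon reading. The neighbour charged with 0.22 mol% of free catalyst holds 46.4% of left-handed product and 19.0% of right-handed product at 3.00 h, and its s stands higher still, at 5.50.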